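**Retrosynthetic overview**

1. Target 22 ⇐ silyl ether 20 (desilylation, acetylation) ⇐ cycloheptanone 18 (α-methylation, dehydrogenation): the enone is installed last.
2. 18 ⇐ hydrindanone 16 by a one-carbon ring expansion: the quaternary ring-fusion carbon shifts onto a bromocarbenoid carbon, so the ketone that controlled the early steps ends up one atom away from the quaternary centre.
3. 16 ⇐ methyl ketone 9 + Grignard reagent 15 (Felkin–Anh addition); 15 comes from 10 + 11 by acylation, CBS reduction and silylation.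
4. 9 ⇐ acetylcyclopentene 8 (face-selective hydrogenation) ⇐ diene ketone 6 (ozonolysis, then aldol condensation closes the cyclopentane).
5. 6 ⇐ 1 + 2 + 3 by catalytic asymmetric conjugate methallylation and trans enolate allylation. Ring order: six-membered ring (present in 1) → five-membered ring (step 2) → seven-membered ring by expansion of the six (step 8).

Assumption: 1, 2, 3, 10 and 11 (11 as its THF solution) are taken as purchasable, and the sense of induction in step 1 is assumed to be selectable by the choice of catalyst enantiomer.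

**Route**

Step 1
Reactants: 1 2-methylcyclohex-2-en-1-one; 2 trimethyl(2-methylallyl)silane; 3 allyl bromide
Product: 6 (2S,3S)-2-allyl-2-methyl-3-(2-methylallyl)cyclohexan-1-one, via trimethylsilyl enol ether 4 (not isolated), via lithium enolate 5 (not isolated)
Conditions: chiral IDPi acid (2 mol%), toluene, −60 °C; then MeLi, THF, 0 °C; then 3, DMPU, −78 → −20 °C
Reagents that add atoms: none
Why: Proposed new method: a confined imidodiphosphorimidate (IDPi) acid is silylated by 2 to a chiral silylium ion pair that O-silylates enone 1; the resulting silyloxy-allyl cation sits in the chiral anion pocket and the methallylsilane adds to C3 on the open face (conjugate Hosomi–Sakurai addition), the β-silyl cation hands Me3Si+ back to the anion and releases the regiodefined silyl enol ether 4 (sets C3 = S); MeLi then unmasks the tetrasubstituted enolate 5, which allyl bromide attacks axially anti to the C3 substituent (trans, sets quaternary C2); closest known reactions are the TiCl4-mediated racemic conjugate Sakurai allylation of enones and silylium–IDPi-catalysed asymmetric Mukaiyama–Michael and Hosomi–Sakurai additions to enoates and aldehydes.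

Step 2
Reactants: 6 (2S,3S)-2-allyl-2-methyl-3-(2-methylallyl)cyclohexan-1-one
Product: 8 (3aS,7aR)-1-acetyl-3a-methyl-3,3a,5,6,7,7a-hexahydro-4H-inden-4-one, via keto-aldehyde 7 (not isolated)
Conditions: O3, CH2Cl2, −78 °C; Me2S, → rt; evaporate (removes CH2O); then KOH, MeOH, 0 °C → rt
Reagents that add atoms: ozone, [O-][O+]=O
Why: Ozonolysis turns the methallyl group into the acetonyl group and the allyl group into the acetaldehyde arm, and under hydroxide the methylene-ketone enolate adds to the aldehyde (intramolecular aldol condensation; the only aldol that can dehydrate to a conjugated enone), closing the cyclopentene without touching the two stereocentres, so the ring fusion stays trans.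

Step 3
Reactants: 8 (3aS,7aR)-1-acetyl-3a-methyl-3,3a,5,6,7,7a-hexahydro-4H-inden-4-one
Product: 9 (1S,3aS,7aS)-1-acetyl-3a-methyloctahydro-4H-inden-4-one
Conditions: H2 (1 atm), 10% Pd/C, EtOAc, rt
Reagents that add atoms: none
Why: Heterogeneous hydrogenation adds H2 to the cyclopentene face opposite the axial angular methyl group (as with ring-D enones of steroids), so the new C1–H is cis to C7a–H and the acetyl group ends up cis to the angular methyl (C1 = S).

Step 4
Reactants: 10 3-bromopropanoyl chloride; 11 isopropenylmagnesium bromide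
Product: 12 5-bromo-2-methylpent-1-en-3-one
Conditions: Fe(acac)3 (3 mol%), THF, −78 °C, 11 added slowly to 10
Reagents that add atoms: none
Why: Iron-catalysed acylation of a Grignard reagent by an acid chloride is far faster at −78 °C than addition to the ketone formed or attack at the alkyl bromide.

Step 5
Reactants: 12 5-bromo-2-methylpent-1-en-3-one
Product: 13 (S)-5-bromo-2-methylpent-1-en-3-ol
Conditions: (R)-Me-CBS (10 mol%), BH3·SMe2, THF, −30 °C; MeOH
Reagents that add atoms: none
Why: Corey–Bakshi–Shibata reduction, in which the isopropenyl group is the large substituent, so the (R)-oxazaborolidine gives the (S)-allylic alcohol by 1,2-reduction.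

Step 6
Reactants: 13 (S)-5-bromo-2-methylpent-1-en-3-ol
Product: 14 (S)-[(5-bromo-2-methylpent-1-en-3-yl)oxy](tert-butyl)dimethylsilane
Conditions: TBSCl, imidazole, DMF, rt
Reagents that add atoms: tert-butyldimethylsilyl chloride, CC(C)(C)[Si](C)(C)Cl
Why: Standard silylation; the TBS ether survives the organolithium bases and IBX used later and is removed in the last step.

Step 7
Reactants: 9 (1S,3aS,7aS)-1-acetyl-3a-methyloctahydro-4H-inden-4-one; 14 (S)-[(5-bromo-2-methylpent-1-en-3-yl)oxy](tert-butyl)dimethylsilane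
Product: 16 (1S,3aS,7aS)-1-[(2S,5S)-5-{[tert-butyl(dimethyl)silyl]oxy}-2-hydroxy-6-methylhept-6-en-2-yl]-3a-methyloctahydro-4H-inden-4-one, via Grignard reagent 15 (not isolated)
Conditions: 14, Mg, THF, 40 °C; then LaCl3·2LiCl, 9, THF, −40 → 0 °C; aq. NH4Cl
Reagents that add atoms: none
Why: Lewis-acid-assisted Grignard 1,2-addition goes to the acetyl group and not to the ring ketone shielded by the adjacent quaternary carbon (the 20-oxo versus 12-oxo steroid reactivity order), and follows the Felkin–Anh model with ring-fusion carbon C7a as the large group, which gives the (S)-carbinol.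

Step 8
Reactants: 16 (1S,3aS,7aS)-1-[(2S,5S)-5-{[tert-butyl(dimethyl)silyl]oxy}-2-hydroxy-6-methylhept-6-en-2-yl]-3a-methyloctahydro-4H-inden-4-one
Product: 18 (1S,3aR,8aS)-1-[(2S,5S)-5-{[tert-butyl(dimethyl)silyl]oxy}-2-hydroxy-6-methylhept-6-en-2-yl]-3a-methyloctahydroazulen-5(1H)-one, via dibromomethyl carbinol 17 (not isolated)
Conditions: CH2Br2, LiTMP (2.5 equiv), THF, −78 °C; then n-BuLi, −95 → 0 °C; aq. NH4Cl
Reagents that add atoms: dibromomethane, BrCBr
Why: One-carbon ring expansion through a β-oxido carbenoid (dibromomethyllithium addition, Br/Li exchange, α-elimination with 1,2-shift), in which the more substituted quaternary α-carbon migrates with retention, so the CH2 is inserted between C3a and the carbonyl and the trans-hydrindanone becomes the trans-hydroazulenone.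

Step 9
Reactants: 18 (1S,3aR,8aS)-1-[(2S,5S)-5-{[tert-butyl(dimethyl)silyl]oxy}-2-hydroxy-6-methylhept-6-en-2-yl]-3a-methyloctahydroazulen-5(1H)-one
Product: 19 (1S,3aR,8aS)-1-[(2S,5S)-5-{[tert-butyl(dimethyl)silyl]oxy}-2-hydroxy-6-methylhept-6-en-2-yl]-3a,6-dimethyloctahydroazulen-5(1H)-one (mixture of C6 epimers)
Conditions: LDA (2.2 equiv), THF, −78 °C; MeI; aq. NH4Cl
Reagents that add atoms: iodomethane, CI
Why: Kinetic enolate alkylation: LDA removes a proton from the unhindered C6 methylene, not from the neopentyl C4 methylene, and the new stereocentre is irrelevant because it becomes sp2 in step 10.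

Step 10
Reactants: 19 (1S,3aR,8aS)-1-[(2S,5S)-5-{[tert-butyl(dimethyl)silyl]oxy}-2-hydroxy-6-methylhept-6-en-2-yl]-3a,6-dimethyloctahydroazulen-5(1H)-one
Product: 20 (1S,3aR,8aS)-1-[(2S,5S)-5-{[tert-butyl(dimethyl)silyl]oxy}-2-hydroxy-6-methylhept-6-en-2-yl]-3a,6-dimethyl-2,3,3a,4,8,8a-hexahydroazulen-5(1H)-one
Conditions: IBX, 4-methoxypyridine N-oxide, DMSO, 40 °C
Reagents that add atoms: none
Why: IBX dehydrogenation of the ketone through its enol can only go towards C6–C7, because C3a carries no hydrogen, and gives the endocyclic 2-methyl enone; the tertiary alcohol and the silyl ether are inert.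

Step 11
Reactants: 20 (1S,3aR,8aS)-1-[(2S,5S)-5-{[tert-butyl(dimethyl)silyl]oxy}-2-hydroxy-6-methylhept-6-en-2-yl]-3a,6-dimethyl-2,3,3a,4,8,8a-hexahydroazulen-5(1H)-one
Product: 22 (3S,6S)-6-[(1S,3aR,8aS)-3a,6-dimethyl-5-oxo-1,2,3,3a,4,5,8,8a-octahydroazulen-1-yl]-6-hydroxy-2-methylhept-1-en-3-yl acetate, via diol 21 (not isolated)
Conditions: TBAF, THF, 0 °C; then Ac2O, Et3N, DMAP (cat.), 0 °C
Reagents that add atoms: acetic anhydride, CC(=O)OC(C)=O
Why: Fluoride desilylation followed by DMAP-catalysed acylation, which acetylates the secondary allylic alcohol and leaves the hindered tertiary alcohol free; no stereocentre is affected.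

**Compound list**

1 | 2-methylcyclohex-2-en-1-one | CC1=CCCCC1=O | starting material
2 | trimethyl(2-methylallyl)silane | C=C(C)C[Si](C)(C)C | starting material
3 | allyl bromide | C=CCBr | starting material
4 | (S)-trimethyl{[2-methyl-3-(2-methylallyl)cyclohex-1-en-1-yl]oxy}silane | CC1=C(O[Si](C)(C)C)CCC[C@H]1CC(C)=C | intermediate (not isolated)
5 | lithium (S)-2-methyl-3-(2-methylallyl)cyclohex-1-en-1-olate | CC1=C(O[Li])CCC[C@H]1CC(C)=C | intermediate (not isolated)
6 | (2S,3S)-2-allyl-2-methyl-3-(2-methylallyl)cyclohexan-1-one (allyl and methallyl trans) | C=CC[C@]1(C)C(=O)CCC[C@H]1CC(C)=C | intermediate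
7 | 2-[(1S,6S)-1-methyl-2-oxo-6-(2-oxopropyl)cyclohexyl]acetaldehyde | O=CC[C@]1(C)C(=O)CCC[C@H]1CC(C)=O | intermediate (not isolated)
8 | (3aS,7aR)-1-acetyl-3a-methyl-3,3a,5,6,7,7a-hexahydro-4H-inden-4-one (trans-fused, C1=C2) | CC(=O)C1=CC[C@]2(C)C(=O)CCC[C@@H]12 | intermediate
9 | (1S,3aS,7aS)-1-acetyl-3a-methyloctahydro-4H-inden-4-one (acetyl cis to angular methyl) | CC(=O)[C@H]1CC[C@]2(C)C(=O)CCC[C@@H]12 | intermediate
10 | 3-bromopropanoyl chloride | O=C(Cl)CCBr | starting material
11 | isopropenylmagnesium bromide | C=C(C)[Mg]Br | starting material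
12 | 5-bromo-2-methylpent-1-en-3-one | C=C(C)C(=O)CCBr | intermediate
13 | (S)-5-bromo-2-methylpent-1-en-3-ol | C=C(C)[C@H](CCBr)O | intermediate
14 | (S)-[(5-bromo-2-methylpent-1-en-3-yl)oxy](tert-butyl)dimethylsilane | C=C(C)[C@H](CCBr)O[Si](C)(C)C(C)(C)C | intermediate
15 | {(S)-3-[(tert-butyldimethylsilyl)oxy]-4-methylpent-4-en-1-yl}magnesium bromide | C=C(C)[C@H](CC[Mg]Br)O[Si](C)(C)C(C)(C)C | intermediate (not isolated)
16 | (1S,3aS,7aS)-1-[(2S,5S)-5-{[tert-butyl(dimethyl)silyl]oxy}-2-hydroxy-6-methylhept-6-en-2-yl]-3a-methyloctahydro-4H-inden-4-one | C=C(C)[C@H](CC[C@](C)(O)[C@H]1CC[C@]2(C)C(=O)CCC[C@@H]12)O[Si](C)(C)C(C)(C)C | intermediate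
17 | (1S,3aS,7aS)-1-[(2S,5S)-5-{[tert-butyl(dimethyl)silyl]oxy}-2-hydroxy-6-methylhept-6-en-2-yl]-4-(dibromomethyl)-3a-methyloctahydro-1H-inden-4-ol (C4 epimers) | C=C(C)[C@H](CC[C@](C)(O)[C@H]1CC[C@]2(C)C(O)(C(Br)Br)CCC[C@@H]12)O[Si](C)(C)C(C)(C)C | intermediate (not isolated)
18 | (1S,3aR,8aS)-1-[(2S,5S)-5-{[tert-butyl(dimethyl)silyl]oxy}-2-hydroxy-6-methylhept-6-en-2-yl]-3a-methyloctahydroazulen-5(1H)-one | C=C(C)[C@H](CC[C@](C)(O)[C@H]1CC[C@]2(C)CC(=O)CCC[C@@H]12)O[Si](C)(C)C(C)(C)C | intermediate
19 | (1S,3aR,8aS)-1-[(2S,5S)-5-{[tert-butyl(dimethyl)silyl]oxy}-2-hydroxy-6-methylhept-6-en-2-yl]-3a,6-dimethyloctahydroazulen-5(1H)-one (C6 epimers) | C=C(C)[C@H](CC[C@](C)(O)[C@H]1CC[C@]2(C)CC(=O)C(C)CC[C@@H]12)O[Si](C)(C)C(C)(C)C | intermediate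
20 | (1S,3aR,8aS)-1-[(2S,5S)-5-{[tert-butyl(dimethyl)silyl]oxy}-2-hydroxy-6-methylhept-6-en-2-yl]-3a,6-dimethyl-2,3,3a,4,8,8a-hexahydroazulen-5(1H)-one | C=C(C)[C@H](CC[C@](C)(O)[C@H]1CC[C@]2(C)CC(=O)C(C)=CC[C@@H]12)O[Si](C)(C)C(C)(C)C | intermediate
21 | (1S,3aR,8aS)-1-[(2S,5S)-2,5-dihydroxy-6-methylhept-6-en-2-yl]-3a,6-dimethyl-2,3,3a,4,8,8a-hexahydroazulen-5(1H)-one | C=C(C)[C@H](CC[C@](C)(O)[C@H]1CC[C@]2(C)CC(=O)C(C)=CC[C@@H]12)O | intermediate (not isolated)
22 | (3S,6S)-6-[(1S,3aR,8aS)-3a,6-dimethyl-5-oxo-1,2,3,3a,4,5,8,8a-octahydroazulen-1-yl]-6-hydroxy-2-methylhept-1-en-3-yl acetate | C=C(C)[C@H](CC[C@](C)(O)[C@H]1CC[C@]2(C)CC(=O)C(C)=CC[C@@H]12)OC(C)=O | target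

**Step count and risks**

Total steps: 11. Longest linear sequence: 8 (steps 1, 2, 3, 7, 8, 9, 10, 11); steps 4–6 make the side chain.

The three steps most likely to fail:

Step 1 (proposed new method). The silylium–IDPi conjugate Sakurai addition may not turn over with an α-methyl enone or may give low ee. The fallback uses known chiral-auxiliary chemistry and sets out from 1 and 3. The lithium anion of the C2-symmetric chiral methallylphosphonamide F1 (n-BuLi, THF, −78 °C; made from 3-chloro-2-methylpropene and trans-N,N′-dimethylcyclohexane-1,2-diamine, auxiliary antipode chosen for the 3S series) adds through its γ-carbon 1,4 to 1. The enolate is allylated in the same flask with 3 to give the trans vinylphosphonamide adduct F2. Ozonolysis of both C=C bonds of F2 (O3; Me2S) gives the methyl ketone and the aldehyde arm directly, so the fallback comes back to the route at keto-aldehyde 7, which is cyclised with KOH as in step 2.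

Step 7. The Grignard reagent may not distinguish the acetyl group from the ring ketone, or may enolise 9. The fallback masks the ring ketone by a redox detour and sets out from 8. Borohydride at low temperature (NaBH4, MeOH/CH2Cl2, −78 → −40 °C) reduces the saturated ring ketone and leaves the conjugated acetyl group, giving the hydroxy enone F3. Hydrogenation (H2, Pd/C) gives the hydroxy methyl ketone F4. Excess 15 then adds to the only carbonyl left and gives the diol F5. Dess–Martin oxidation of the secondary alcohol (the tertiary one is inert) comes back to the route at 16. This fallback fixes chemoselectivity only; the Felkin–Anh selectivity at the new carbinol is unchanged.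

Step 8. The carbenoid expansion may migrate the wrong carbon, or the strong bases may not be tolerated this late. The fallback is a stepwise cationic semipinacol and sets out from 16. Phenylselenomethyllithium (from bis(phenylseleno)methane and n-BuLi, THF, −78 °C) adds to the ring ketone and gives the isolable β-hydroxy selenide F6. Se-methylation (MeI, AgBF4, CH2Cl2) makes the selenonium leaving group, which departs with 1,2-shift of the more substituted ring carbon. This comes back to the route at 18.

Further compounds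
F1 | step 1 | trans-1,3-dimethyl-2-(2-methylprop-2-en-1-yl)octahydro-1H-1,3,2-benzodiazaphosphole 2-oxide (one enantiomer; auxiliary stereochemistry not shown here or in F2) | C=C(C)CP1(=O)N(C)C2CCCCC2N1C
F2 | step 1 | (2S,3S)-2-allyl-3-[(E)-3-(trans-1,3-dimethyl-2-oxidooctahydro-1H-1,3,2-benzodiazaphosphol-2-yl)-2-methylallyl]-2-methylcyclohexan-1-one | C=CC[C@]1(C)C(=O)CCC[C@H]1C/C(C)=C/P1(=O)N(C)C2CCCCC2N1C
F3 | step 7 | 1-[(3aS,7aR)-4-hydroxy-3a-methyl-3a,4,5,6,7,7a-hexahydro-3H-inden-1-yl]ethan-1-one (C4 epimers) | CC(=O)C1=CC[C@]2(C)C(O)CCC[C@@H]12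
F4 | step 7 | 1-[(1S,3aS,7aS)-4-hydroxy-3a-methyloctahydro-1H-inden-1-yl]ethan-1-one (C4 epimers) | CC(=O)[C@H]1CC[C@]2(C)C(O)CCC[C@@H]12
F5 | step 7 | (1S,3aS,7aS)-1-[(2S,5S)-5-{[tert-butyl(dimethyl)silyl]oxy}-2-hydroxy-6-methylhept-6-en-2-yl]-3a-methyloctahydro-1H-inden-4-ol (C4 epimers) | C=C(C)[C@H](CC[C@](C)(O)[C@H]1CC[C@]2(C)C(O)CCC[C@@H]12)O[Si](C)(C)C(C)(C)C
F6 | step 8 | (1S,3aS,7aS)-1-[(2S,5S)-5-{[tert-butyl(dimethyl)silyl]oxy}-2-hydroxy-6-methylhept-6-en-2-yl]-3a-methyl-4-[(phenylselanyl)methyl]octahydro-1H-inden-4-ol (C4 epimers) | C=C(C)[C@H](CC[C@](C)(O)[C@H]1CC[C@]2(C)C(O)(C[Se]c3ccccc3)CCC[C@@H]12)O[Si](C)(C)C(C)(C)C
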